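**Plan**

1. Unit P is the 6,7-dihydroxycoumarin that carries the ether oxygen on C5; unit Q is the 7-hydroxycoumarin bonded through C6. Retrosynthesis first cuts the three O–CH3 bonds, then in unit Q the C4–O bond (triflate) and the C3–C4 bond (Claisen), leaving a methyl 2,4-dihydroxybenzoate whose ester carbon is C4 of Q.
2. Feature used: in unit Q the oxygens on C7 and C8a are meta and the ether oxygen on C6 sits next to the unsubstituted C5, so the benzene ring of Q is the folded form of a 3,5-dioxo ester ending in an α-aryloxy β-methoxy enone; cutting C4a–C5 of Q opens the ring to that chain.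
3. The chain is cut at the ketone C–C bond next to the enone (acid chloride plus the bis-silyl dienol ether of methyl acetoacetate), at the enol-ether carbon (methyl formate) and at O–CH2 (SN2 on tert-butyl bromoacetate), so the diaryl ether oxygen is never made by arylation; the lactone of unit P goes back to 3,4,5-trimethoxyphenol.
4. Forward order: pyranone of unit P, then the chain, then the benzene ring of unit Q, then the pyranone of unit Q, then removal of the three methyl groups.
5. Stereochemistry: the target has no stereocentre; the only stereo-elements on the way are C=C geometries, set by a (Z)-selective olefination (needed for lactonization) and by enol-ether formation (erased in the ring closure).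

Key step: step 12

Remark: a coumarin oxygenated on C5, C6 and C7 needs a benzaldehyde with oxygen on both ortho carbons; 3,4,5-trimethoxyphenol gives this pattern as a single formylation isomer, and the two ortho oxygens are told apart by pivalate protection and chelation-controlled demethylation.
Remark: 10 and 17 are tautomeric mixtures drawn in one form; the double-bond geometry of 14 and 15 is undefined and of no consequence.

**Route**

Step 1
Reactants: 1 3,4,5-trimethoxyphenol
Product: 2 6-hydroxy-2,3,4-trimethoxybenzaldehyde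
Conditions: MgCl2, Et3N, (CH2O)n, MeCN, reflux; 1 M HCl
Reagents that add atoms: paraformaldehyde (as formaldehyde), C=O
Why: Magnesium-phenoxide-directed ortho-formylation delivers formaldehyde only next to the phenol oxygen, and because C2 and C6 of 1 are equivalent a single aldehyde should result.

Step 2
Reactants: 2 6-hydroxy-2,3,4-trimethoxybenzaldehyde
Product: 3 2-formyl-3,4,5-trimethoxyphenyl pivalate
Conditions: pivaloyl chloride, Et3N, DMAP (cat.), CH2Cl2, 0 → 25 °C
Reagents that add atoms: pivaloyl chloride, CC(C)(C)C(Cl)=O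
Why: DMAP-catalysed O-acylation masks the future lactone oxygen of unit P as an ester that cannot be cleaved through the aldehyde–boron chelate of the next step.

Step 3
Reactants: 3 2-formyl-3,4,5-trimethoxyphenyl pivalate
Product: 4 2-formyl-3-hydroxy-4,5-dimethoxyphenyl pivalate
Conditions: BCl3 (1.2 equiv), CH2Cl2, –78 → 0 °C; H2O
Reagents that add atoms: none
Why: Chelation-controlled demethylation, in which BCl3 bound to the aldehyde oxygen reaches only the adjacent methoxy group through a six-membered chelate, should free the future C5 oxygen of unit P while the two remote methyl ethers and the pivalate stay.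

Step 4
Reactants: 4 2-formyl-3-hydroxy-4,5-dimethoxyphenyl pivalate; 5 tert-butyl bromoacetate
Product: 6 tert-butyl 2-[2-formyl-5,6-dimethoxy-3-(pivaloyloxy)phenoxy]acetate
Conditions: K2CO3, DMF, 25 °C
Reagents that add atoms: none
Why: Williamson ether synthesis (SN2 on the primary α-bromo ester) at the only free phenol places the future diaryl ether oxygen on carbon, and carbonate at room temperature is too weak to enolize the new aryloxyacetate, so aldol closure onto the aldehyde should not compete.

Step 5
Reactants: 6 tert-butyl 2-[2-formyl-5,6-dimethoxy-3-(pivaloyloxy)phenoxy]acetate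
Product: 8 tert-butyl 2-[(6,7-dimethoxy-2-oxo-2H-chromen-5-yl)oxy]acetate, via (Z)-cinnamate ester 7 (not isolated)
Conditions: (CF3CH2O)2P(O)CH2CO2Me, KN(SiMe3)2, 18-crown-6, THF, –78 °C; then K2CO3 (cat.), MeOH, 25 °C; dilute HCl
Reagents that add atoms: methyl bis(2,2,2-trifluoroethyl)phosphonoacetate, COC(=O)CP(=O)(OCC(F)(F)F)OCC(F)(F)F
Why: The Still–Gennari variant of the Horner–Wadsworth–Emmons olefination should give the (Z)-cinnamate, and methanolysis of the pivalate then frees a phenoxide cis to the methyl ester, which lactonizes to the pyranone of unit P.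

Step 6
Reactants: 8 tert-butyl 2-[(6,7-dimethoxy-2-oxo-2H-chromen-5-yl)oxy]acetate; 9 methyl formate
Product: 10 tert-butyl 2-[(6,7-dimethoxy-2-oxo-2H-chromen-5-yl)oxy]-3-hydroxyprop-2-enoate (enol of the 2-formyl ester)
Conditions: NaH, THF, 0 → 25 °C; 1 M HCl; used crude
Reagents that add atoms: none
Why: Crossed Claisen condensation with methyl formate at the only enolizable carbon is driven by the stabilized sodium enolate of the α-formyl ester, and a lactone opened by methoxide is the cis-cinnamate, which recloses on acidification.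

Step 7
Reactants: 10 tert-butyl 2-[(6,7-dimethoxy-2-oxo-2H-chromen-5-yl)oxy]-3-hydroxyprop-2-enoate
Product: 11 tert-butyl (Z)-2-[(6,7-dimethoxy-2-oxo-2H-chromen-5-yl)oxy]-3-methoxyprop-2-enoate
Conditions: Me2SO4, K2CO3, acetone, 25 °C
Reagents that add atoms: dimethyl sulfate, COS(=O)(=O)OC
Why: O-Alkylation of the formyl-ester enolate by the hard electrophile dimethyl sulfate should give the β-methoxyacrylate with methoxy trans to the ester carbonyl, i.e. (Z), a geometry that is not carried into the target.

Step 8
Reactants: 11 tert-butyl (Z)-2-[(6,7-dimethoxy-2-oxo-2H-chromen-5-yl)oxy]-3-methoxyprop-2-enoate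
Product: 12 (Z)-2-[(6,7-dimethoxy-2-oxo-2H-chromen-5-yl)oxy]-3-methoxyprop-2-enoic acid
Conditions: CF3CO2H, CH2Cl2, 25 °C
Reagents that add atoms: none
Why: Acidolysis of the tert-butyl ester through the tert-butyl cation should leave the push–pull enol ether, the lactone and the aryl ethers untouched under anhydrous acid.

Step 9
Reactants: 13 methyl acetoacetate
Product: 14 methyl 3-(trimethylsilyloxy)but-2-enoate
Conditions: Me3SiCl, Et3N, hexane, 25 °C
Reagents that add atoms: chlorotrimethylsilane, C[Si](C)(C)Cl
Why: O-Silylation of the enol of a β-keto ester under soft enolization with Et3N is a standard silyl enol ether formation.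

Step 10
Reactants: 14 methyl 3-(trimethylsilyloxy)but-2-enoate
Product: 15 1-methoxy-1,3-bis(trimethylsilyloxy)buta-1,3-diene
Conditions: LiN(iPr)2, THF, –78 °C; Me3SiCl, –78 → 0 °C
Reagents that add atoms: chlorotrimethylsilane, C[Si](C)(C)Cl
Why: γ-Deprotonation with LiN(iPr)2 and O-silylation of the ester dienolate give the bis-silyl dienol ether, a masked dianion of methyl acetoacetate.

Step 11
Reactants: 12 (Z)-2-[(6,7-dimethoxy-2-oxo-2H-chromen-5-yl)oxy]-3-methoxyprop-2-enoic acid; 15 1-methoxy-1,3-bis(trimethylsilyloxy)buta-1,3-diene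
Product: 17 methyl (Z)-6-[(6,7-dimethoxy-2-oxo-2H-chromen-5-yl)oxy]-7-methoxy-3,5-dioxohept-6-enoate, via acid chloride 16 (not isolated)
Conditions: (COCl)2, DMF (cat.), CH2Cl2, 0 → 25 °C, evaporate; then 15, CH2Cl2, –78 → 0 °C; cold aq. NaHCO3; used without chromatography
Reagents that add atoms: none
Why: The acid chloride acylates the terminal carbon of the bis-silyl dienol ether without Lewis acid (vinylogous Mukaiyama-type C-acylation), being far more electrophilic than the enol-ether carbon or the lactone, and the cold buffered work-up should keep the new diketone from closing under acid.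

Step 12
Reactants: 17 methyl (Z)-6-[(6,7-dimethoxy-2-oxo-2H-chromen-5-yl)oxy]-7-methoxy-3,5-dioxohept-6-enoate
Product: 18 methyl 5-[(6,7-dimethoxy-2-oxo-2H-chromen-5-yl)oxy]-2,4-dihydroxybenzoate
Conditions: Mg(OMe)2 (3 equiv), MeOH, 0 → 50 °C; then 1 M HCl
Reagents that add atoms: none
Why: Mg(OMe)2 converts 17 into its magnesium enolates, the β-keto ester enolate adds through C2 to C7 of the β-methoxy enone, methoxide is expelled and two enolizations aromatize the new ring, so that the C2–C7 bond becomes C4a–C5 of unit Q. The closest known reaction type is the base-induced aldol-type cycloaromatization of 3,5-dioxoalkanoates, together with the addition–elimination of β-dicarbonyl carbanions to alkoxymethylene ketones. The benzene ring closes in a 6-endo-trig mode, the C6=C7 bond lying inside the ring. No stereocentre is formed and the enol-ether geometry is erased in the tetrahedral adduct. The selectivity needed is attack by carbon C2 and not by the enol oxygen on C3, which would give a 4-pyranone; magnesium holds the enolate oxygens in chelates and leaves carbon as the nucleophilic site, O-closure is reversible under methoxide whereas C-closure ends in an aromatic phenoxide, and C6 bears no hydrogen so no Claisen-type closure onto the ester can compete. Acidic work-up recloses the lactone of unit P if methoxide has opened it.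

Step 13
Reactants: 18 methyl 5-[(6,7-dimethoxy-2-oxo-2H-chromen-5-yl)oxy]-2,4-dihydroxybenzoate
Product: 19 methyl 5-[(6,7-dimethoxy-2-oxo-2H-chromen-5-yl)oxy]-2-hydroxy-4-methoxybenzoate
Conditions: MeI (1.1 equiv), K2CO3, acetone, 25 °C
Reagents that add atoms: iodomethane, CI
Why: Williamson methylation should take the more acidic, non-chelated 4-hydroxy group, since the 2-hydroxy group is hydrogen-bonded to the ester carbonyl, and the new methyl ether keeps O7 of unit Q out of the later triflation.

Step 14
Reactants: 19 methyl 5-[(6,7-dimethoxy-2-oxo-2H-chromen-5-yl)oxy]-2-hydroxy-4-methoxybenzoate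
Product: 21 6-[(6,7-dimethoxy-2-oxo-2H-chromen-5-yl)oxy]-4-hydroxy-7-methoxy-2H-chromen-2-one, via O-acetate 20 (not isolated)
Conditions: LiN(SiMe3)2 (1.05 equiv), THF, –78 °C; AcCl, –78 → 0 °C; LiN(SiMe3)2 (2.5 equiv), –78 → 0 °C; 1 M HCl
Reagents that add atoms: acetyl chloride, CC(Cl)=O
Why: O-Acetylation of the lithium phenoxide is followed by an intramolecular Claisen (Dieckmann-type) condensation in which the acetate enolate attacks the ortho ester in a 6-exo-trig closure and methoxide leaves, so that the ester carbon becomes C4 of unit Q in a 4-hydroxycoumarin held as its stable enolate.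

Step 15
Reactants: 21 6-[(6,7-dimethoxy-2-oxo-2H-chromen-5-yl)oxy]-4-hydroxy-7-methoxy-2H-chromen-2-one
Product: 22 6-[(6,7-dimethoxy-2-oxo-2H-chromen-5-yl)oxy]-7-methoxy-2-oxo-2H-chromen-4-yl trifluoromethanesulfonate
Conditions: (CF3SO2)2O, Et3N, CH2Cl2, –20 °C
Reagents that add atoms: trifluoromethanesulfonic anhydride, O=S(=O)(OS(=O)(=O)C(F)(F)F)C(F)(F)F
Why: Sulfonylation of the acidic vinylogous-acid hydroxyl gives the enol triflate, the usual activation of a 4-hydroxycoumarin.

Step 16
Reactants: 22 6-[(6,7-dimethoxy-2-oxo-2H-chromen-5-yl)oxy]-7-methoxy-2-oxo-2H-chromen-4-yl trifluoromethanesulfonate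
Product: 23 6,7-dimethoxy-5-[(7-methoxy-2-oxo-2H-chromen-6-yl)oxy]-2H-chromen-2-one
Conditions: Pd(OAc)2 (5 mol %), PPh3, HCO2H, Et3N, DMF, 60 °C
Reagents that add atoms: none
Why: Palladium-catalysed formate reduction of an enol triflate (oxidative addition to zerovalent palladium formed in situ, exchange for formate, loss of CO2, reductive elimination of C4–H) should leave both lactones and both C3=C4 bonds intact.

Step 17
Reactants: 23 6,7-dimethoxy-5-[(7-methoxy-2-oxo-2H-chromen-6-yl)oxy]-2H-chromen-2-one
Product: 24 6,7-dihydroxy-5-[(7-hydroxy-2-oxo-2H-chromen-6-yl)oxy]-2H-chromen-2-one (CNP0197949.0)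
Conditions: BBr3 (excess), CH2Cl2, –78 → 25 °C; then MeOH, H2O
Reagents that add atoms: none
Why: Lewis-acid cleavage of the three aryl methyl ethers by BBr3 (bromide attack at methyl) should spare the coumarin lactones and the diaryl ether, as in the demethylation of simple methoxycoumarins.

**Compound list**

1 | 3,4,5-trimethoxyphenol | COc1cc(O)cc(OC)c1OC | starting material
2 | 6-hydroxy-2,3,4-trimethoxybenzaldehyde | COc1cc(O)c(C=O)c(OC)c1OC | intermediate
3 | 2-formyl-3,4,5-trimethoxyphenyl pivalate | COc1cc(OC(=O)C(C)(C)C)c(C=O)c(OC)c1OC | intermediate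
4 | 2-formyl-3-hydroxy-4,5-dimethoxyphenyl pivalate | COc1cc(OC(=O)C(C)(C)C)c(C=O)c(O)c1OC | intermediate
5 | tert-butyl bromoacetate | CC(C)(C)OC(=O)CBr | starting material
6 | tert-butyl 2-[2-formyl-5,6-dimethoxy-3-(pivaloyloxy)phenoxy]acetate | COc1cc(OC(=O)C(C)(C)C)c(C=O)c(OCC(=O)OC(C)(C)C)c1OC | intermediate
7 | methyl (Z)-3-[2-(2-tert-butoxy-2-oxoethoxy)-3,4-dimethoxy-6-(pivaloyloxy)phenyl]prop-2-enoate (not isolated) | COC(=O)/C=C\c1c(OC(=O)C(C)(C)C)cc(OC)c(OC)c1OCC(=O)OC(C)(C)C | intermediate
8 | tert-butyl 2-[(6,7-dimethoxy-2-oxo-2H-chromen-5-yl)oxy]acetate | CC(C)(C)OC(=O)COc1c(OC)c(OC)cc2oc(=O)ccc12 | intermediate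
9 | methyl formate | COC=O | starting material
10 | tert-butyl 2-[(6,7-dimethoxy-2-oxo-2H-chromen-5-yl)oxy]-3-hydroxyprop-2-enoate (enol of the 2-formyl ester, tautomer and E/Z mixture) | CC(C)(C)OC(=O)C(Oc1c(OC)c(OC)cc2oc(=O)ccc12)=CO | intermediate
11 | tert-butyl (Z)-2-[(6,7-dimethoxy-2-oxo-2H-chromen-5-yl)oxy]-3-methoxyprop-2-enoate | CC(C)(C)OC(=O)/C(Oc1c(OC)c(OC)cc2oc(=O)ccc12)=C/OC | intermediate
12 | (Z)-2-[(6,7-dimethoxy-2-oxo-2H-chromen-5-yl)oxy]-3-methoxyprop-2-enoic acid | OC(=O)/C(Oc1c(OC)c(OC)cc2oc(=O)ccc12)=C/OC | intermediate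
13 | methyl acetoacetate | COC(=O)CC(C)=O | starting material
14 | methyl 3-(trimethylsilyloxy)but-2-enoate (geometry undefined) | COC(=O)C=C(C)O[Si](C)(C)C | intermediate
15 | 1-methoxy-1,3-bis(trimethylsilyloxy)buta-1,3-diene (geometry undefined) | COC(O[Si](C)(C)C)=CC(=C)O[Si](C)(C)C | intermediate
16 | (Z)-2-[(6,7-dimethoxy-2-oxo-2H-chromen-5-yl)oxy]-3-methoxyprop-2-enoyl chloride (not isolated) | ClC(=O)/C(Oc1c(OC)c(OC)cc2oc(=O)ccc12)=C/OC | intermediate
17 | methyl (Z)-6-[(6,7-dimethoxy-2-oxo-2H-chromen-5-yl)oxy]-7-methoxy-3,5-dioxohept-6-enoate | COC(=O)CC(=O)CC(=O)/C(Oc1c(OC)c(OC)cc2oc(=O)ccc12)=C/OC | intermediate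
18 | methyl 5-[(6,7-dimethoxy-2-oxo-2H-chromen-5-yl)oxy]-2,4-dihydroxybenzoate | COC(=O)c1cc(Oc2c(OC)c(OC)cc3oc(=O)ccc23)c(O)cc1O | intermediate
19 | methyl 5-[(6,7-dimethoxy-2-oxo-2H-chromen-5-yl)oxy]-2-hydroxy-4-methoxybenzoate | COC(=O)c1cc(Oc2c(OC)c(OC)cc3oc(=O)ccc23)c(OC)cc1O | intermediate
20 | methyl 2-acetoxy-5-[(6,7-dimethoxy-2-oxo-2H-chromen-5-yl)oxy]-4-methoxybenzoate (not isolated) | COC(=O)c1cc(Oc2c(OC)c(OC)cc3oc(=O)ccc23)c(OC)cc1OC(C)=O | intermediate
21 | 6-[(6,7-dimethoxy-2-oxo-2H-chromen-5-yl)oxy]-4-hydroxy-7-methoxy-2H-chromen-2-one | COc1cc2oc(=O)cc(O)c2cc1Oc1c(OC)c(OC)cc2oc(=O)ccc12 | intermediate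
22 | 6-[(6,7-dimethoxy-2-oxo-2H-chromen-5-yl)oxy]-7-methoxy-2-oxo-2H-chromen-4-yl trifluoromethanesulfonate | COc1cc2oc(=O)cc(OS(=O)(=O)C(F)(F)F)c2cc1Oc1c(OC)c(OC)cc2oc(=O)ccc12 | intermediate
23 | 6,7-dimethoxy-5-[(7-methoxy-2-oxo-2H-chromen-6-yl)oxy]-2H-chromen-2-one | COc1cc2oc(=O)ccc2cc1Oc1c(OC)c(OC)cc2oc(=O)ccc12 | intermediate
24 | 6,7-dihydroxy-5-[(7-hydroxy-2-oxo-2H-chromen-6-yl)oxy]-2H-chromen-2-one | O=c1ccc2cc(Oc3c(O)c(O)cc4oc(=O)ccc34)c(O)cc2o1 | target

**Step count and risks**

Total step count: 17. Longest linear sequence: 15 steps (steps 1–8 and 11–17, from 1); steps 9 and 10 are the side branch to diene 15.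

Steps most likely to fail:

Step 12. The ring may close through the enol oxygen on C3 instead of carbon C2, or methoxide may cleave the poly-carbonyl chain, so that little benzenoid product forms. The fallback sets out from acid 12 and ties the troublesome oxygen into a ring. Acid chloride 16, made as in step 11, acylates the exocyclic carbon of the lithium dienolate of 2,2,6-trimethyl-4H-1,3-dioxin-4-one (LiN(SiMe3)2, THF, –78 °C) to give 6-[(3Z)-3-[(6,7-dimethoxy-2-oxo-2H-chromen-5-yl)oxy]-4-methoxy-2-oxobut-3-en-1-yl]-2,2-dimethyl-4H-1,3-dioxin-4-one F1. In this compound the oxygen that corresponds to O3 is an acetal oxygen and cannot attack C7, so Et3N or Cs2CO3 can only close through C5 of the dioxinone. With loss of methanol this gives 6-[(6,7-dimethoxy-2-oxo-2H-chromen-5-yl)oxy]-7-hydroxy-2,2-dimethyl-4H-1,3-benzodioxin-4-one F2. K2CO3 in MeOH then opens the acetonide ester, and the route is rejoined at 18.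

Step 11. Acid liberated during the acylation (HCl, Me3SiCl) may close the freshly formed enol-ether diketone through oxygen, and the diene may be desilylated before it is acylated, so that 17 cannot be obtained clean. The fallback sets out from 12 and uses the O-closed form as a stable mask. The acylation is run as before, but the crude product is stirred with CF3CO2H in CH2Cl2 until O-closure is complete, giving methyl 2-{5-[(6,7-dimethoxy-2-oxo-2H-chromen-5-yl)oxy]-4-oxo-4H-pyran-2-yl}acetate F3, which can be purified. KOH in MeOH at reflux then adds methoxide to C6 of the pyranone, the ring opens to the enolate of 17, and this recloses through carbon and aromatizes (the known pyranone-to-resorcylate ring transformation). After acidification the route is rejoined at 18.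

Step 14. The aryl acetate enolate may fragment to ketene and phenoxide before it cyclizes, or base may attack the lactone of unit P, so that the 4-hydroxycoumarin is not formed. The fallback sets out from 19 and gives up the ester carbon. LiOH in THF/H2O followed by acid gives 5-[(6,7-dimethoxy-2-oxo-2H-chromen-5-yl)oxy]-2-hydroxy-4-methoxybenzoic acid F4. Thermal decarboxylation (DMSO, 150 °C) gives 5-(4-hydroxy-2-methoxyphenoxy)-6,7-dimethoxy-2H-chromen-2-one F5. Pd(OAc)2-catalysed hydroarylation of ethyl propiolate in CF3CO2H/CH2Cl2, ortho to the hydroxyl and para to the methoxy group, followed by lactonization, builds the pyranone of unit Q directly. The route is rejoined at 23, bypassing steps 14–16.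

Further compounds
F1 | step 12 | 6-[(3Z)-3-[(6,7-dimethoxy-2-oxo-2H-chromen-5-yl)oxy]-4-methoxy-2-oxobut-3-en-1-yl]-2,2-dimethyl-4H-1,3-dioxin-4-one | CC1(C)OC(=O)C=C(CC(=O)/C(Oc2c(OC)c(OC)cc3oc(=O)ccc23)=C/OC)O1
F2 | step 12 | 6-[(6,7-dimethoxy-2-oxo-2H-chromen-5-yl)oxy]-7-hydroxy-2,2-dimethyl-4H-1,3-benzodioxin-4-one | CC1(C)OC(=O)c2cc(Oc3c(OC)c(OC)cc4oc(=O)ccc34)c(O)cc2O1
F3 | step 11 | methyl 2-{5-[(6,7-dimethoxy-2-oxo-2H-chromen-5-yl)oxy]-4-oxo-4H-pyran-2-yl}acetate | COC(=O)Cc1cc(=O)c(Oc2c(OC)c(OC)cc3oc(=O)ccc23)co1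
F4 | step 14 | 5-[(6,7-dimethoxy-2-oxo-2H-chromen-5-yl)oxy]-2-hydroxy-4-methoxybenzoic acid | OC(=O)c1cc(Oc2c(OC)c(OC)cc3oc(=O)ccc23)c(OC)cc1O
F5 | step 14 | 5-(4-hydroxy-2-methoxyphenoxy)-6,7-dimethoxy-2H-chromen-2-one | COc1cc(O)ccc1Oc1c(OC)c(OC)cc2oc(=O)ccc12
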